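**Assumption:** Pakyonol has no stereogenic centre and its 20-membered ring is conformationally mobile, so the "single enantiomer" is simply the achiral compound drawn by the SMILES.

**Retrosynthetic overview** (ring A = methoxy ring, B = para-phenylene, C = phenol ring, D = meta-phenylene)
1. Pakyonol ⇐ hydrogenation of an A–C≡C–D alkyne and Pd hydroxylation of a ring-C aryl chloride (masked OH) on the finished 20-membered macrocycle.
2. That macrocycle ⇐ N2-extruding ring contraction (21 → 20) of a macrocyclic 1,1-dibenzyl-2-tosylhydrazine, made in the same pot by stapling a bis(benzyl bromide) with TsNHNH2; this forms the macrocycle and the B–CH2CH2–C bond.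
3. Bis(benzyl bromide) ⇐ double benzylic bromination of a dimethyl diarylalkyne ⇐ one-pot double Sonogashira of two aryl bromides with trimethylsilylacetylene.
4. The two aryl bromides (A–O–B and C–O–D diaryl ethers) ⇐ iodide-selective Ullmann couplings from 2-iodophenol, p-cresol (used twice) and 1-bromo-3-iodobenzene.
5. Ring order: all four benzene rings are bought; the only ring formed is the macrocycle (21-membered, then contracted to 20).

**Step 1**
Reactants: 1 2-iodophenol
Product: 2 1-iodo-2-methoxybenzene
Conditions: MeI, K2CO3, acetone, reflux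
Reagents that add atoms: iodomethane CI
Why: Williamson O-methylation (SN2 on MeI by the phenoxide) installs the target's only methyl ether cleanly at the start.

**Step 2**
Reactants: 2 1-iodo-2-methoxybenzene
Product: 3 4-bromo-2-iodo-1-methoxybenzene
Conditions: NBS, MeCN, rt to 50 °C
Reagents that add atoms: N-bromosuccinimide O=C1CCC(=O)N1Br
Why: Electrophilic aromatic bromination of an anisole with NBS in MeCN goes para to OMe, which places Br at the future ring A bridge carbon without regiochemical ambiguity.

**Step 3**
Reactants: 3 4-bromo-2-iodo-1-methoxybenzene; 4 4-methylphenol (p-cresol)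
Product: 5 4-bromo-1-methoxy-2-(4-methylphenoxy)benzene
Conditions: CuI (10 mol%), picolinic acid (20 mol%), K3PO4, DMSO, 80 °C
Reagents that add atoms: none
Why: Ullmann-type Cu-catalysed C–O coupling reacts at the C–I bond far faster than at the electron-rich C–Br bond, so the A–O–B ether forms with the bromide kept.

**Step 4**
Reactants: 4 4-methylphenol
Product: 6 2-chloro-4-methylphenol
Conditions: SO2Cl2 (1.0 eq), CH2Cl2, 0 °C to rt
Reagents that add atoms: sulfuryl chloride O=S(=O)(Cl)Cl
Why: Electrophilic aromatic chlorination of a para-blocked phenol goes ortho to OH; the chloride is a masked hydroxyl that survives Cu, Pd(PPh3), radical bromination and base.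

**Step 5**
Reactants: 6 2-chloro-4-methylphenol; 7 1-bromo-3-iodobenzene
Product: 8 1-(3-bromophenoxy)-2-chloro-4-methylbenzene
Conditions: 7 (1.3 eq), CuI (10 mol%), picolinic acid (20 mol%), K3PO4, DMSO, 80 °C
Reagents that add atoms: none
Why: Ullmann-type C–O coupling is again selective for the aryl iodide over the aryl bromide and aryl chloride, giving the C–O–D ether with the ring D bromide kept.

**Step 6**
Reactants: 5 4-bromo-1-methoxy-2-(4-methylphenoxy)benzene; 9 ethynyltrimethylsilane; 8 1-(3-bromophenoxy)-2-chloro-4-methylbenzene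
Product: 12 2-chloro-1-(3-{[4-methoxy-3-(4-methylphenoxy)phenyl]ethynyl}phenoxy)-4-methylbenzene, via aryl(trimethylsilyl)alkyne 10 (not isolated), via terminal arylalkyne 11 (not isolated)
Conditions: 5, 9 (1.1 eq), PdCl2(PPh3)2 (4 mol%), CuI (8 mol%), Et3N, PhMe, 80 °C (sealed); then 8, DBU, H2O (0.4 eq), 80 °C
Reagents that add atoms: none
Why: One-pot sequential Sonogashira coupling with in-situ DBU/water desilylation joins rings A and D through a C2 unit, and PPh3-ligated Pd leaves the aryl chloride untouched.

**Step 7**
Reactants: 12 2-chloro-1-(3-{[4-methoxy-3-(4-methylphenoxy)phenyl]ethynyl}phenoxy)-4-methylbenzene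
Product: 13 4-(bromomethyl)-1-[3-({3-[4-(bromomethyl)phenoxy]-4-methoxyphenyl}ethynyl)phenoxy]-2-chlorobenzene
Conditions: NBS (2.1 eq), AIBN (10 mol%), PhCF3, 85 °C
Reagents that add atoms: N-bromosuccinimide O=C1CCC(=O)N1Br
Why: Wohl–Ziegler radical bromination can only hit the two aryl methyl groups, because the A–D bridge is still an alkyne and there are no other benzylic C–H bonds.

**Step 8**
Reactants: 13 4-(bromomethyl)-1-[3-({3-[4-(bromomethyl)phenoxy]-4-methoxyphenyl}ethynyl)phenoxy]-2-chlorobenzene
Product: 16 chloroalkyne macrocycle (pakyonol ring system in which Cl replaces the phenolic OH while C≡C replaces the ring A–ring D CH2CH2 bridge), via macrocyclic tosylhydrazide 14 (not isolated), via macrocyclic isodiazene 15 (not isolated)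
Conditions: TsNHNH2 (1.05 eq), i-Pr2NEt (2.5 eq), MeCN, 60 °C, syringe-pump addition of 13 (final 2 mM); then t-BuOK (4 eq), 70 °C
Reagents that add atoms: none
Why: Proposed new method: with only a non-deprotonating amine base the terminal NH2 of p-toluenesulfonyl hydrazide is benzylated twice (the second time intramolecularly under high dilution) to give the 21-membered 1,1-dibenzyl-2-tosylhydrazine 14; t-BuOK then removes the N–H, sulfinate leaves to give isodiazene 15, which loses N2 to a geminate benzyl/benzyl radical pair that recombines to the B–CH2CH2–C bond, a stepwise radical ring contraction from 21 to 20 members; the closest known reactions are the base fragmentation of acyclic 1,1-dibenzyl-2-arenesulfonylhydrazines to bibenzyls, isodiazene-based nitrogen deletion of dibenzylamines, and N',N'-dialkylation of hydrazides by bis-benzylic dihalides, none of which has been used as a one-pot traceless staple to close and contract a macrocycle.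

**Step 9**
Reactants: 16 chloroalkyne macrocycle
Product: 17 alkyne analogue of pakyonol (pakyonol in which C≡C replaces the ring A–ring D CH2CH2 bridge)
Conditions: tBuBrettPhos Pd G3 (4 mol%), KOH (3 eq), 1,4-dioxane/H2O, 90 °C; then aq. HCl
Reagents that add atoms: potassium hydroxide [K+].[OH-]
Why: Pd-catalysed hydroxylation of aryl chlorides (C–O cross-coupling with hydroxide) tolerates electron-rich, ortho-substituted chlorides and unmasks the ring C phenol; the internal alkyne and ethers are inert to it.

**Step 10**
Reactants: 17 alkyne analogue of pakyonol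
Product: 18 pakyonol
Conditions: H2 (1 atm), 10% Pd/C, EtOAc/EtOH, rt
Reagents that add atoms: none
Why: Heterogeneous catalytic hydrogenation saturates the diarylalkyne to the A–CH2CH2–D bridge without touching diaryl ethers, the methyl ether or the phenol; no stereocentre is created.

**Compound list**
1 | 2-iodophenol | Oc1ccccc1I | starting material
2 | 1-iodo-2-methoxybenzene | COc1ccccc1I | intermediate
3 | 4-bromo-2-iodo-1-methoxybenzene | COc1ccc(Br)cc1I | intermediate
4 | 4-methylphenol (p-cresol) | Cc1ccc(O)cc1 | starting material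
5 | 4-bromo-1-methoxy-2-(4-methylphenoxy)benzene | COc1ccc(Br)cc1Oc1ccc(C)cc1 | intermediate
6 | 2-chloro-4-methylphenol | Cc1ccc(O)c(Cl)c1 | intermediate
7 | 1-bromo-3-iodobenzene | Brc1cccc(I)c1 | starting material
8 | 1-(3-bromophenoxy)-2-chloro-4-methylbenzene | Cc1ccc(Oc2cccc(Br)c2)c(Cl)c1 | intermediate
9 | ethynyltrimethylsilane | C#C[Si](C)(C)C | starting material
10 | {[4-methoxy-3-(4-methylphenoxy)phenyl]ethynyl}trimethylsilane | COc1ccc(C#C[Si](C)(C)C)cc1Oc1ccc(C)cc1 | intermediate
11 | 4-ethynyl-1-methoxy-2-(4-methylphenoxy)benzene | COc1ccc(C#C)cc1Oc1ccc(C)cc1 | intermediate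
12 | 2-chloro-1-(3-{[4-methoxy-3-(4-methylphenoxy)phenyl]ethynyl}phenoxy)-4-methylbenzene | COc1ccc(C#Cc2cccc(Oc3ccc(C)cc3Cl)c2)cc1Oc1ccc(C)cc1 | intermediate
13 | 4-(bromomethyl)-1-[3-({3-[4-(bromomethyl)phenoxy]-4-methoxyphenyl}ethynyl)phenoxy]-2-chlorobenzene | COc1ccc(C#Cc2cccc(Oc3ccc(CBr)cc3Cl)c2)cc1Oc1ccc(CBr)cc1 | intermediate
14 | macrocyclic tosylhydrazide (21-membered ring; the ring B and ring C benzylic CH2 groups both on one N that carries NH–Ts) | COc1ccc2cc1Oc1ccc(cc1)CN(NS(=O)(=O)c1ccc(C)cc1)Cc1ccc(c(Cl)c1)Oc1cccc(c1)C#C2 | intermediate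
15 | macrocyclic isodiazene (1,1-diazene of the same 21-membered ring) | COc1ccc2cc1Oc1ccc(cc1)C[N+](=[N-])Cc1ccc(c(Cl)c1)Oc1cccc(c1)C#C2 | intermediate
16 | chloroalkyne macrocycle (20-membered; Cl for OH on ring C, C≡C between rings A and D) | COc1ccc2cc1Oc1ccc(cc1)CCc1ccc(c(Cl)c1)Oc1cccc(c1)C#C2 | intermediate
17 | alkyne analogue of pakyonol (C≡C between rings A and D) | COc1ccc2cc1Oc1ccc(cc1)CCc1ccc(c(O)c1)Oc1cccc(c1)C#C2 | intermediate
18 | pakyonol | COc1ccc2cc1Oc1ccc(cc1)CCc1ccc(c(O)c1)Oc1cccc(c1)CC2 | target

**Total step count:** 10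
**Longest linear sequence:** 8 (steps 1, 2, 3, 6, 7, 8, 9, 10)

**Three steps most likely to fail**

Step 8 (the proposed new step). The hydrazide may alkylate at the sulfonamide nitrogen, oligomerise, or lose sulfinate after only one alkylation. The fallback uses known chemistry and sets out from 13. Double N-alkylation of 2-nitrobenzenesulfonamide with 13 (Cs2CO3, DMF, high dilution) gives the macrocyclic N-nosyl dibenzylamine F2. Thiophenol/K2CO3 removes the nosyl group to give the macrocyclic secondary dibenzylamine F3. Nitrogen deletion of F3 with the anomeric amide N-(benzyloxy)-N-(pivaloyloxy)-4-(trifluoromethyl)benzamide (THF, 45 °C) proceeds through the same isodiazene and comes back to the route at 16.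

Step 7. Double monobromination can stall or over-brominate, and traces of Br2 may attack the anisole ring or the alkyne. The fallback sets out from 12. Both methyl groups are deliberately driven to the gem-dibromide with excess NBS under irradiation, giving the bis(dibromomethyl) compound F1. Each CHBr2 is then reduced back by one bromine with diethyl phosphite/i-Pr2NEt (THF, 0 °C), which comes back to the route at 13.

Step 9. C–O reductive elimination on a hindered, electron-rich aryl chloride inside a macrocycle may be slow. The fallback sets out from 16. Miyaura borylation (Pd2(dba)3/XPhos, B2pin2, KOAc, dioxane, 100 °C) converts the chloride into the aryl pinacol boronate F4. Oxidation of F4 with H2O2/NaOH gives the phenol and comes back to the route at 17.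

**Further compounds**
F1 | step 7 | 2-chloro-4-(dibromomethyl)-1-[3-({3-[4-(dibromomethyl)phenoxy]-4-methoxyphenyl}ethynyl)phenoxy]benzene | COc1ccc(C#Cc2cccc(Oc3ccc(C(Br)Br)cc3Cl)c2)cc1Oc1ccc(C(Br)Br)cc1
F2 | step 8 | macrocyclic N-(2-nitrobenzenesulfonyl) dibenzylamine (21-membered ring, N between the ring B and ring C CH2 groups) | COc1ccc2cc1Oc1ccc(cc1)CN(S(=O)(=O)c1ccccc1[N+](=O)[O-])Cc1ccc(c(Cl)c1)Oc1cccc(c1)C#C2
F3 | step 8 | macrocyclic secondary dibenzylamine (21-membered ring, NH between the ring B and ring C CH2 groups) | COc1ccc2cc1Oc1ccc(cc1)CNCc1ccc(c(Cl)c1)Oc1cccc(c1)C#C2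
F4 | step 9 | aryl pinacol boronate of the macrocycle (Bpin in place of Cl on ring C of 16) | COc1ccc2cc1Oc1ccc(cc1)CCc1ccc(c(B3OC(C)(C)C(C)(C)O3)c1)Oc1cccc(c1)C#C2
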